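Readings and results were computed with constants of no real substance, and the scatter is random.

The pitfall with a flask like west is to count equivalents and take what is charged for what reacts.

| flask | substrate | coupling partner | capture agent | remark | time |
|---|---|---|---|---|---|
| maple | 0.10 M | 0.10 M | 0.10 M | run made earlier |  |
| larch | 0.10 M | 0.16 M | 0.10 M | run made earlier |  |
| alder | 0.10 M | 0.23 M | 0.10 M | run made earlier |  |
| south-west | 0.10 M | 0.0800 M | 0.100 M |  | 8.0 h |
| north | 0.10 M | 0.200 M | 0.100 M |  | 8.0 h |
| west | 0.10 M | 0.300 M | 0.100 M |  | 8.0 h |

| run | time / h | single product / % | double product / % | substrate / % |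
|---|---|---|---|---|
| maple | 0.500 | 31.7 | 8.0 | 59.0 |
| maple | 1.33 | 35.0 | 14.9 | 47.6 |
| maple | 2.50 | 34.0 | 16.7 | 45.1 |
| maple | 4.00 | 30.7 | 16.8 | 44.4 |
| maple | 6.00 | 27.3 | 16.6 | 45.9 |
| larch | 0.500 | 37.3 | 16.1 | 46.6 |
| larch | 1.33 | 37.0 | 24.7 | 33.2 |
| larch | 2.50 | 34.9 | 28.6 | 32.0 |
| larch | 4.00 | 32.1 | 28.5 | 30.4 |
| larch | 6.00 | 27.6 | 29.3 | 31.2 |
| alder | 1.00 | 36.8 | 32.6 | 27.7 |
| alder | 2.50 | 32.8 | 39.6 | 21.5 |
| alder | 3.00 | 30.9 | 41.5 | 21.5 |
| alder | 5.00 | 27.6 | 42.0 | 20.6 |
| alder | 6.00 | 26.9 | 41.6 | 20.3 |

(standard deviation of a reading: 0.5 percentage points)

* which of these holds the largest part of the substrate at the end of south-west (double product / substrate / single product)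
* which of these holds the largest part of the substrate at the end of north (double product / substrate / single product)
* which of these holds the largest part of the substrate at the end of west (double product / substrate / single product)
* single product at the end of west, in percent of the substrate charged



*What do the runs say about the coupling partner?* Each substrate turned has taken one partner and each double product a second, so c(substrate) × (substrate turned + double product) is the partner found in product. In larch at 6.00 h that leaves 0.0619 M unfound, yet substrate had nearly stopped, at 32.0% after 2.50 h and 31.2% at the end. So I take that partner to be gone by an unseen path.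

*What will you carry forward?* Follow one partner molecule: it reaches product or it is lost. At their last readings, maple, larch and alder give chances of 70.7%, 61.3% and 52.7%, at 1.00, 1.60 and 2.30 equivalents. This chance, partner found in product over partner charged, is the partner share, a selectivity.

*But substrate stood at 0.10 M in maple, larch and alder. Why equivalents?* I cannot show it; it is a bet. If loss is partner meeting partner and use is partner meeting substrate, the odds at the fork follow c(coupling partner)/c(substrate).

*And west?* At 3.00 equivalents it lies beyond alder, so I continue the line through larch and alder. My share is 44.2%, which makes substrate turned plus double product 132% of the substrate charged. That sum does not give single product.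

*What does the forecast say?* It gives substrate for south-west, double product for north, double product for west, and 20% single product in west, reasoning that “Single product therefore leaks slowly to something unseen”.

West ends at 20.6% single product, and the forecast's three choices hold. West's self-condensation product stands at 0.0812 M, two partner each, which is 54.2% of the partner charged. The partner share read from west's end is 45.8%, against my 44.2%.

    substrate + coupling partner → single product (k = 0.340 L mol⁻¹ min⁻¹)
    coupling partner + single product → double product (k = 0.290 L mol⁻¹ min⁻¹)
    2 coupling partner → self-condensation product (k = 0.140 L mol⁻¹ min⁻¹)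
    single product + capture agent → trapped intermediate (k = 0.0110 L mol⁻¹ min⁻¹)

The forecast's answer for west, double product, does not carry over to one neighbour flask. West with 0.25 M substrate has 1.20 equivalents, between maple and larch, so the share reads 67.6% and substrate turned plus double product 81.1%. Computed, that flask holds 39.4% substrate and 21.0% double product, so substrate turned plus double product comes to 81.6%; its largest part is substrate, with single product at 26.0%.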